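Ring A, in clerodane-type numbering C5–C6–C7(OAc)–C8(=CH2)–C9(Me)–C10(H), is disconnected into a cyclobutanone (C5, C6, C7, C10) plus two carbons (C8, C9). In the key step a rhodium catalyst cleaves the C7–C10 bond of a cis-fused cyclobutanone, a ring absent from the target, and inserts the internal π-bond of a tethered 1,1-disubstituted allene. C7–C8 and C9–C10 form, the six-membered ring A and the furan-fused seven-membered ring C close, and the enone with the C8 methylene and the quaternary C9 methyl centre appears in one operation. The feature exploited is the 1,4-relationship of oxygenated C7 and C10–H across C5/C6. The precursor, a bicyclo[4.2.0]octanone bearing a furyl β-allenyl ketone, comes from an enantioselective cyclobutenone Diels–Alder reaction.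

Key step: step 11

Remark (numbering): C1 = CH bearing the furan, C2 = ring CH2, C3 = olefinic CH, C4 = lactone α-carbon, C5 = quaternary carbon bearing C19H2O, C6 = CH2, C7 = CHOAc, C8 = C(=C17H2), C9 = C(C20H3), C10 = central CH, C11 = CH2, C12 = ketone, C13/C16 = furan C3/C2, C18 = lactone C=O; ring A = C5–C10, ring B = C1–C5 + C10, ring C = C1, C10, C9, C11, C12, C13, C16; β-face = face of H-10, C19 and C20.

Remark (assumption): the sense of induction of the oxazaborolidinium catalyst in step 6 is assigned by analogy with 2-cycloalkenones; the mirror-image catalyst is used if the antipode of 9 forms.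

Step 1
Reactants: 1 3-bromofuran-2-carbaldehyde; 2 triethyl 4-phosphonocrotonate
Product: 3 ethyl (2E,4E)-5-(3-bromofuran-2-yl)penta-2,4-dienoate
Conditions: LiN(SiMe3)2, THF, −78 °C to rt
Reagents that add atoms: none
Why: Vinylogous Horner–Wadsworth–Emmons olefination, in which the γ-deprotonated phosphonocrotonate adds to the aldehyde through its phosphorus-bearing carbon and eliminates to the (2E,4E)-dienoate (new C1=C2 bond, no stereocentre).

Step 2
Reactants: 3 ethyl (2E,4E)-5-(3-bromofuran-2-yl)penta-2,4-dienoate
Product: 4 (2E,4E)-5-(3-bromofuran-2-yl)penta-2,4-dien-1-ol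
Conditions: i-Bu2AlH (2.2 equiv), CH2Cl2, −78 °C; aq. KNaC4H4O6 work-up
Reagents that add atoms: none
Why: 1,2-Reduction of the conjugated ester with i-Bu2AlH at low temperature gives the dienol without touching the aryl bromide or the diene.

Step 3
Reactants: 4 (2E,4E)-5-(3-bromofuran-2-yl)penta-2,4-dien-1-ol
Product: 5 tert-butyl{[(2E,4E)-5-(3-bromofuran-2-yl)penta-2,4-dien-1-yl]oxy}dimethylsilane
Conditions: TBSCl, imidazole, DMF, 0 °C to rt
Reagents that add atoms: tert-butyldimethylsilyl chloride, CC(C)(C)[Si](C)(C)Cl
Why: Imidazole-mediated silylation of the primary allylic alcohol masks C18–OH for the Lewis-acidic cycloaddition.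

Step 4
Reactants: 6 tert-butyldimethyl(prop-2-yn-1-yloxy)silane
Product: 7 3-{[(tert-butyldimethylsilyl)oxy]methyl}-4,4-dichlorocyclobut-2-en-1-one
Conditions: Cl3CCOCl, Zn(Cu), Et2O/DME, rt
Reagents that add atoms: trichloroacetyl chloride, ClC(Cl)(Cl)C(Cl)=O
Why: Thermal [2+2] cycloaddition of dichloroketene generated in situ with the terminal alkyne places the ketene carbonyl carbon on the unsubstituted alkyne carbon and gives the 3-substituted 4,4-dichlorocyclobutenone.

Step 5
Reactants: 7 3-{[(tert-butyldimethylsilyl)oxy]methyl}-4,4-dichlorocyclobut-2-en-1-one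
Product: 8 3-{[(tert-butyldimethylsilyl)oxy]methyl}cyclobut-2-en-1-one
Conditions: Zn, AcOH, TMEDA, EtOH, 0 °C to rt
Reagents that add atoms: none
Why: Zinc-mediated reductive dechlorination of the α,α-dichloroketone in buffered acetic acid removes both chlorines and leaves the strained enone (C10=C5, C7=O) and the silyl ether intact.

Step 6
Reactants: 5 tert-butyl{[(2E,4E)-5-(3-bromofuran-2-yl)penta-2,4-dien-1-yl]oxy}dimethylsilane; 8 3-{[(tert-butyldimethylsilyl)oxy]methyl}cyclobut-2-en-1-one
Product: 9 cis-fused 5-(3-bromofuran-2-yl)-1,2-bis{[(tert-butyldimethylsilyl)oxy]methyl}bicyclo[4.2.0]oct-3-en-7-one (bicyclooctane locants; four-membered ring, 2-CH2OTBS and 5-furyl on one face, 1-CH2OTBS on the other)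
Conditions: (R)-B-(o-tolyl)oxazaborolidine from (R)-α,α-diphenylprolinol (20 mol %), Tf2NH (18 mol %), CH2Cl2, −78 °C to −20 °C
Reagents that add atoms: none
Why: Lewis-acid-catalysed endo Diels–Alder reaction of a strain-activated cyclobutenone, in which the furyl-bearing diene terminus C1 bonds to the enone α-carbon C10 and C4 to the β-carbon C5 (aryl-directed "ortho" regiochemistry), the carbonyl-bearing four-membered ring lies endo so that C6/C7, the furyl group and C18 come out on one face with C19 on the other, and the chiral oxazaborolidinium ion selects the enone face, which sets C5, C10 and C1 (and C4, erased later).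

Step 7
Reactants: 9 Diels–Alder adduct
Product: 10 5-(3-bromofuran-2-yl)-1,2-bis(hydroxymethyl)bicyclo[4.2.0]oct-3-en-7-one (same configuration as 9)
Conditions: HF·pyridine, pyridine, THF, 0 °C to rt
Reagents that add atoms: none
Why: Fluoride-mediated cleavage of both primary silyl ethers under buffered, non-basic conditions frees the C18 and C19 carbinols without epimerising the cyclobutanone.

Step 8
Reactants: 10 diol
Product: 12 conjugated 18,19-lactone (C3=C4) carrying the cis-fused C5–C6–C7(=O)–C10 cyclobutanone and the 3-bromofuran-2-yl group at C1, via trans-fused β,γ-unsaturated lactone 11 (not isolated)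
Conditions: TEMPO (20 mol %), PhI(OAc)2 (2.5 equiv), CH2Cl2, rt; aq. NaHCO3/Na2S2O3 wash; crude in CH2Cl2, DBU (0.3 equiv), rt
Reagents that add atoms: none
Why: TEMPO/PhI(OAc)2 oxidative lactonisation of the 1,4-diol starts at the less hindered C18 carbinol (C19–OH is neopentyl) and so puts the carbonyl on C4, and DBU then moves the C2=C3 double bond into conjugation (C3=C4) through the lactone dienolate, which erases the C4 stereocentre and the trans ring fusion.

Step 9
Reactants: 12 conjugated lactone bromide; 13 tributyl(1-ethoxyethenyl)stannane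
Product: 14 enol ether (12 with C(OEt)=CH2 in place of Br at furan C3)
Conditions: Pd(PPh3)4 (5 mol %), toluene, 100 °C
Reagents that add atoms: none
Why: Stille cross-coupling of the heteroaryl bromide with the α-ethoxyvinylstannane under neutral conditions installs C12 and C11 as an enol ether while ketone, lactone and alkene stay untouched.

Step 10
Reactants: 14 enol ether; 15 but-2-yn-1-ol
Product: 18 β-allenyl ketone (furan C3 carries C(=O)CH2C(CH3)=C=CH2), via mixed ketal 16 (not isolated), via but-2-ynyl enol ether 17 (not isolated)
Conditions: 15 (5 equiv), EtCO2H (10 mol %), 4 Å MS, toluene, 110 °C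
Reagents that add atoms: none
Why: Saucy–Marbet reaction, in which acid-catalysed exchange of the ethyl enol ether for the propargylic alcohol is followed by propargyl Claisen ([3,3]-sigmatropic) rearrangement that forms the C11–C9 bond and delivers the β-allenyl ketone with C20 on C9 and the C8=C17 terminus, without base that would conjugate the allene.

Step 11
Reactants: 18 β-allenyl ketone
Product: 19 pentacyclic α-methylene ketone (target skeleton with C7=O)
Conditions: [Rh(CO)2Cl]2 (5 mol %), P(C6F5)3 (12 mol %), 1,4-dioxane, 130 °C, sealed tube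
Reagents that add atoms: none
Why: Proposed new method: Monovalent rhodium adds oxidatively to the strained C7–C10 bond of the cyclobutanone (insertion into C6–C7 is reversible and leads nowhere), the acyl group migrates to the central allene carbon C8 to give an acyl-substituted π-allyl complex of trivalent rhodium, and C–C reductive elimination between C10 and the substituted allyl terminus C9 releases the α-methylene ketone and the catalyst. The closest known reactions are the rhodium-catalysed carboacylations ("cut-and-sew") of alkynes and olefins tethered to cyclobutanones and the (4+2)/(4+1) couplings of cyclobutanones with tethered allenes; the combination of an α-tethered saturated cyclobutanone, an allene and a seven-membered tether ring has no precedent. Ring A closes as the six-membered ring of a formal (4+2) through the C7–C8 bond, and ring C closes in a 7-exo mode through the C9–C10 bond, the C8=C17 bond staying exocyclic. C10 keeps its configuration because oxidative addition and reductive elimination both proceed with retention, and the new quaternary centre C9 is controlled by the furyl ketone tether anchored at C1, which can deliver C9 only to the α-face of C10 with C11 syn to C1 (cis A/C fusion, C20 on the convex β-face). The step needs cleavage of the more substituted acyl–carbon bond, insertion of the internal rather than the terminal allene π-bond and (4+2) rather than (4+1) closure, and all three are secured by the short tether, since every alternative would need an eight- or nine-membered or bridged ring.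

Step 12
Reactants: 19 pentacyclic α-methylene ketone
Product: 20 7α-allylic alcohol (deacetyl target)
Conditions: NaBH4, CeCl3·7H2O, MeOH, −78 °C
Reagents that add atoms: none
Why: Luche 1,2-reduction of the α-methylene ketone, which is more electrophilic than the vinylogous-ester-like furyl ketone and the unsaturated lactone at −78 °C, with hydride delivered equatorially from the convex β-face because the axial trajectory is blocked by the axial C4 and C11 branches of the bowl-shaped all-cis tricycle, sets the 7α (axial) hydroxyl.

Step 13
Reactants: 20 7α-allylic alcohol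
Product: 21 CNP0273675.2 (target)
Conditions: Ac2O, DMAP (cat.), pyridine, CH2Cl2, 0 °C to rt
Reagents that add atoms: acetic anhydride, CC(=O)OC(C)=O
Why: DMAP-catalysed acylation of the hindered secondary allylic alcohol with acetic anhydride gives the acetate with retention at C7.

Compound list
1 | 3-bromofuran-2-carbaldehyde | O=Cc1occc1Br | starting material
2 | triethyl 4-phosphonocrotonate | CCOC(=O)/C=C/CP(=O)(OCC)OCC | starting material
3 | ethyl (2E,4E)-5-(3-bromofuran-2-yl)penta-2,4-dienoate | CCOC(=O)/C=C/C=C/c1occc1Br | intermediate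
4 | (2E,4E)-5-(3-bromofuran-2-yl)penta-2,4-dien-1-ol | OC/C=C/C=C/c1occc1Br | intermediate
5 | tert-butyl{[(2E,4E)-5-(3-bromofuran-2-yl)penta-2,4-dien-1-yl]oxy}dimethylsilane | CC(C)(C)[Si](C)(C)OC/C=C/C=C/c1occc1Br | intermediate
6 | tert-butyldimethyl(prop-2-yn-1-yloxy)silane | C#CCO[Si](C)(C)C(C)(C)C | starting material
7 | 3-{[(tert-butyldimethylsilyl)oxy]methyl}-4,4-dichlorocyclobut-2-en-1-one | O=C1C=C(CO[Si](C)(C)C(C)(C)C)C1(Cl)Cl | intermediate
8 | 3-{[(tert-butyldimethylsilyl)oxy]methyl}cyclobut-2-en-1-one | O=C1C=C(CO[Si](C)(C)C(C)(C)C)C1 | intermediate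
9 | endo Diels–Alder adduct, 5-(3-bromofuran-2-yl)-1,2-bis{[(tert-butyldimethylsilyl)oxy]methyl}bicyclo[4.2.0]oct-3-en-7-one | O=C1C[C@@]2(CO[Si](C)(C)C(C)(C)C)[C@@H](CO[Si](C)(C)C(C)(C)C)C=C[C@@H](c3occc3Br)[C@@H]12 | intermediate
10 | 5-(3-bromofuran-2-yl)-1,2-bis(hydroxymethyl)bicyclo[4.2.0]oct-3-en-7-one | O=C1C[C@@]2(CO)[C@@H](CO)C=C[C@@H](c3occc3Br)[C@@H]12 | intermediate
11 | trans-fused β,γ-unsaturated 18,19-lactone (C2=C3) with cyclobutanone and bromofuryl group | O=C1C[C@@]23COC(=O)[C@H]2C=C[C@@H](c4occc4Br)[C@@H]13 | intermediate (not isolated)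
12 | conjugated 18,19-lactone (C3=C4) with cis-fused cyclobutanone and 3-bromofuran-2-yl at C1 | O=C1C[C@@]23COC(=O)C2=CC[C@@H](c4occc4Br)[C@@H]13 | intermediate
13 | tributyl(1-ethoxyethenyl)stannane | CCCC[Sn](CCCC)(CCCC)C(=C)OCC | starting material
14 | enol ether, 12 with 1-ethoxyethenyl in place of Br | O=C1C[C@@]23COC(=O)C2=CC[C@@H](c4occc4C(=C)OCC)[C@@H]13 | intermediate
15 | but-2-yn-1-ol | CC#CCO | starting material
16 | mixed ethyl but-2-ynyl ketal (both epimers at the ketal carbon) | O=C1C[C@@]23COC(=O)C2=CC[C@@H](c4occc4C(C)(OCC)OCC#CC)[C@@H]13 | intermediate (not isolated)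
17 | but-2-ynyl enol ether | O=C1C[C@@]23COC(=O)C2=CC[C@@H](c4occc4C(=C)OCC#CC)[C@@H]13 | intermediate (not isolated)
18 | β-allenyl ketone, furan C3 bearing 3-methylpenta-3,4-dienoyl (key-step substrate) | O=C1C[C@@]23COC(=O)C2=CC[C@@H](c4occc4C(=O)CC(C)=C=C)[C@@H]13 | intermediate
19 | pentacyclic α-methylene ketone (C7=O) | C=C1C(=O)C[C@@]23COC(=O)C2=CC[C@H]2c4occc4C(=O)C[C@]1(C)[C@H]23 | intermediate
20 | 7α-allylic alcohol | C=C1[C@@H](O)C[C@@]23COC(=O)C2=CC[C@H]2c4occc4C(=O)C[C@]1(C)[C@H]23 | intermediate
21 | CNP0273675.2 | C=C1[C@@H](OC(C)=O)C[C@@]23COC(=O)C2=CC[C@H]2c4occc4C(=O)C[C@]1(C)[C@H]23 | target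

Total step count: 13. Longest linear sequence: 11 steps (steps 1–3 and 6–13); steps 4–5 make the dienophile.

Steps most likely to fail

1. Step 11 (proposed new method). The rhodacycle may lose CO to give a cyclopropane, the allene may close in a (4+1) sense, or the β-allenyl ketone may isomerise to the dienone before insertion. The fallback uses known chemistry and sets out from bromide 12. Pd(PPh3)4/Me3SnSnMe3 gives the arylstannane F1. Stille acylation with pent-3-ynoyl chloride F2 (from pent-3-ynoic acid and (COCl)2) gives the but-2-ynyl ketone F3. The established rhodium-catalysed carboacylation of an internal alkyne tethered to the α-carbon of a cyclobutanone ([Rh(CO)2Cl]2, P(C6F5)3, dioxane, 130 °C) gives the 8-methyl C8=C9 enone F4. Me2CuLi/TMSCl (enones react far faster than the α-branched unsaturated lactone) adds the C20 methyl to C9 from the convex face and traps the enolate as the trimethylsilyl enol ether F5. Saegusa–Ito oxidation (Pd(OAc)2, MeCN) can eliminate only towards C17 and returns to the route at 19.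

2. Step 6. The β-alkyl cyclobutenone may be too unreactive towards the 1,4-disubstituted diene, regio- or enantioselectivity may erode, or the acid may decompose the furyl diene. The fallback sets out from diene 5 and uses a doubly activated dienophile. Commercial methyl 3-oxocyclobutane-1-carboxylate is brominated to the bromo ketone F6 and dehydrobrominated with Et3N to methyl 3-oxocyclobut-1-ene-1-carboxylate F7. Catalysis by the appropriate enantiomer of the B-(o-tolyl)oxazaborolidinium ion, under otherwise the same conditions, gives the adduct F8 (C19 as CO2Me). LiAlH4 reduces ester and ketone to the diol F9, and HF·pyridine gives the triol F10. Excess TEMPO/PhI(OAc)2 oxidises the 1,4-diol to the lactone and the cyclobutanol to the ketone, and DBU then gives 12, where the route is rejoined.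

3. Step 10. The acid may hydrolyse the enol ether to the methyl ketone, or the β-allenyl ketone may isomerise to the conjugated dienone at 110 °C. The fallback sets out from 12 by way of the arylstannane F1 described above and from 15. Orthoester Claisen rearrangement of 15 with triethyl orthoacetate gives ethyl 3-methylpenta-3,4-dienoate F11, LiOH gives the acid F12 and (COCl)2 the acid chloride F13. Neutral Stille acylation of F1 with F13 (Pd(PPh3)4, toluene) gives 18 directly.

Further compounds
F1 | step 11 | arylstannane, 12 with SnMe3 in place of Br | O=C1C[C@@]23COC(=O)C2=CC[C@@H](c4occc4[Sn](C)(C)C)[C@@H]13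
F2 | step 11 | pent-3-ynoyl chloride | CC#CCC(Cl)=O
F3 | step 11 | but-2-ynyl ketone, furan C3 bearing pent-3-ynoyl | O=C1C[C@@]23COC(=O)C2=CC[C@@H](c4occc4C(=O)CC#CC)[C@@H]13
F4 | step 11 | pentacyclic 8-methyl C8=C9 enone | CC=1C(=O)C[C@@]23COC(=O)C2=CC[C@H]2c4occc4C(=O)CC=1[C@H]23
F5 | step 11 | trimethylsilyl enol ether C7(OSiMe3)=C8(CH3) with C9 methyl | CC1=C(O[Si](C)(C)C)C[C@@]23COC(=O)C2=CC[C@H]2c4occc4C(=O)C[C@]1(C)[C@H]23
F6 | step 6 | methyl 2-bromo-3-oxocyclobutane-1-carboxylate | COC(=O)C1CC(=O)C1Br
F7 | step 6 | methyl 3-oxocyclobut-1-ene-1-carboxylate | COC(=O)C1=CC(=O)C1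
F8 | step 6 | Diels–Alder adduct with CO2Me on C5 | O=C1C[C@@]2(C(=O)OC)[C@@H](CO[Si](C)(C)C(C)(C)C)C=C[C@@H](c3occc3Br)[C@@H]12
F9 | step 6 | cyclobutanol diol, C18 silyl ether (carbinol epimers) | OC1C[C@@]2(CO)[C@@H](CO[Si](C)(C)C(C)(C)C)C=C[C@@H](c3occc3Br)[C@@H]12
F10 | step 6 | triol | OC1C[C@@]2(CO)[C@@H](CO)C=C[C@@H](c3occc3Br)[C@@H]12
F11 | step 10 | ethyl 3-methylpenta-3,4-dienoate | CCOC(=O)CC(C)=C=C
F12 | step 10 | 3-methylpenta-3,4-dienoic acid | OC(=O)CC(C)=C=C
F13 | step 10 | 3-methylpenta-3,4-dienoyl chloride | ClC(=O)CC(C)=C=C
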